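**Retrosynthetic overview**

1. The target is a 2,4-trans-4-arylflavan (upper unit, u; rings A(u), C(u), B(u)) joined through C4(u)–C6(l) to an all-cis flavan-3,4-diol (lower unit, l); the six phenols travel as benzyl ethers and are freed last.
2. Ring C(l) is closed late by Mitsunobu O1(l)–C2(l) bond formation on an all-erythro triol derivative. That comes from OsO4 addition to a Z-alkene, made from a propargylic alcohol (C4(l) by asymmetric alkynylation of a salicylaldehyde obtained by ortho-formylation of ring A(l)).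
3. Ring B(u) is put on C2(u) by arylzinc substitution of a 2-sulfonylchroman, trans to the aryl group on C4(u).
4. Feature and key disconnection: C4(u) is bonded to C4a(u), whose ring neighbour C8a(u) carries O1(u). A 2-hydroxyarylboronic acid can therefore deliver the C4(u)–C4a(u) bond by rhodium/chiral-diene 1,4-addition to a cinnamaldehyde (its β-carbon is C4(u) and already bears ring A(l)), and then the O1(u)–C2(u) bond by hemiacetalisation, which closes ring C(u).
5. Ring order: C(u) in step 8, C(l) in step 19; the boronic acid is made from 2,3-dihydroxybenzaldehyde and the enal from 2,3,4-trihydroxybenzaldehyde.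

Key step: step 8

Notation: locants carry (u) or (l) as above; Bn = benzyl, MOM = methoxymethyl, TBS = tert-butyldimethylsilyl; Fl = (2S,4R)-7,8-bis(benzyloxy)-2-[4-(benzyloxy)phenyl]chroman-4-yl. In Fl the centre C4(u) has the same spatial arrangement as the centre called S before ring A(l) carries a carbon at C4a(l) and called S again in the target; only the CIP ranking of the two aryl groups changes.

Assumption: the sense of induction of (S,S)-Ph-bod* in step 8 and of (S)-BINOL in step 14 is taken over from simple model substrates; if either proves opposite, the enantiomeric ligand is used and nothing else changes.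

**Route**

Step 1
Reactants: 1 2,3-dihydroxybenzaldehyde
Product: 2 2,3-bis(benzyloxy)benzaldehyde
Conditions: BnBr, K2CO3, DMF, 60 °C
Reagents that add atoms: benzyl bromide BrCc1ccccc1
Why: Williamson etherification of both phenols with K2CO3 in DMF is routine and leaves the aldehyde untouched.

Step 2
Reactants: 2 2,3-bis(benzyloxy)benzaldehyde
Product: 4 2,3-bis(benzyloxy)phenol, via 2,3-bis(benzyloxy)phenyl formate 3 (not isolated)
Conditions: mCPBA, CH2Cl2, rt; then K2CO3 (cat.), MeOH, rt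
Reagents that add atoms: 3-chloroperbenzoic acid OOC(=O)c1cccc(Cl)c1
Why: Baeyer–Villiger (Dakin-type) oxidation, in which the electron-rich ortho-alkoxyaryl group migrates in preference to hydride to give formate 3, which mild methanolysis cleaves.

Step 3
Reactants: 4 2,3-bis(benzyloxy)phenol
Product: 5 2,3-bis(benzyloxy)-6-bromophenol
Conditions: t-BuNH2 (2 equiv), Br2 (1 equiv), toluene, −30 °C; then 4, −78 °C
Reagents that add atoms: bromine BrBr
Why: Amine-directed electrophilic bromination, in which the N-bromoamine delivers bromine through the hydrogen-bonded phenol to the only free ortho carbon (also para to an OBn group) at a temperature where para attack should be suppressed.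

Step 4
Reactants: 5 2,3-bis(benzyloxy)-6-bromophenol
Product: 8 [3,4-bis(benzyloxy)-2-hydroxyphenyl]boronic acid, via lithium 2,3-bis(benzyloxy)-6-lithiophenolate 6 (not isolated), via dilithium [3,4-bis(benzyloxy)-2-oxidophenyl]tri(propan-2-yloxy)borate 7 (not isolated)
Conditions: n-BuLi (2.2 equiv), THF, −78 °C; B(OiPr)3, −78 °C to rt; aq. HCl
Reagents that add atoms: triisopropyl borate CC(C)OB(OC(C)C)OC(C)C; water O
Why: Lithiation–borylation, in which phenol deprotonation and fast bromine–lithium exchange at −78 °C (faster than benzylic deprotonation) give aryllithium 6, which is trapped by the borate and hydrolysed.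

Step 5
Reactants: 9 2,3,4-trihydroxybenzaldehyde
Product: 10 2,3-dihydroxy-4-(methoxymethoxy)benzaldehyde
Conditions: MOMCl (1.05 equiv), i-Pr2NEt (1.1 equiv), CH2Cl2/THF, 0 °C
Reagents that add atoms: chloromethyl methyl ether COCCl
Why: Selective Williamson-type alkylation, since the 4-OH (para to CHO) is the most acidic and the 2-OH is tied up in a hydrogen bond to the carbonyl, so one equivalent of MOMCl should go to O4.

Step 6
Reactants: 10 2,3-dihydroxy-4-(methoxymethoxy)benzaldehyde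
Product: 11 2,3-bis(benzyloxy)-4-(methoxymethoxy)benzaldehyde
Conditions: BnBr, K2CO3, DMF, 60 °C
Reagents that add atoms: benzyl bromide BrCc1ccccc1
Why: Williamson etherification of the two remaining phenols, the MOM acetal being stable to base.

Step 7
Reactants: 11 2,3-bis(benzyloxy)-4-(methoxymethoxy)benzaldehyde
Product: 12 (E)-3-[2,3-bis(benzyloxy)-4-(methoxymethoxy)phenyl]prop-2-enal
Conditions: Ph3P=CHCHO, toluene, 90 °C
Reagents that add atoms: (triphenylphosphoranylidene)acetaldehyde O=CC=P(c1ccccc1)(c1ccccc1)c1ccccc1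
Why: Wittig reaction with the stabilised formylmethylene ylide should give the E-enal, whose lower electrophilicity limits a second homologation.

Step 8
Reactants: 8 [3,4-bis(benzyloxy)-2-hydroxyphenyl]boronic acid; 12 (E)-3-[2,3-bis(benzyloxy)-4-(methoxymethoxy)phenyl]prop-2-enal
Product: 14 (4S)-7,8-bis(benzyloxy)-4-[2,3-bis(benzyloxy)-4-(methoxymethoxy)phenyl]chroman-2-ol (both C2 epimers), via (3R)-3-[3,4-bis(benzyloxy)-2-hydroxyphenyl]-3-[2,3-bis(benzyloxy)-4-(methoxymethoxy)phenyl]propanal 13 (not isolated)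
Conditions: Rh(acac)(C2H4)2 (3 mol %), (S,S)-Ph-bod* [(1S,4S)-2,5-diphenylbicyclo[2.2.2]octa-2,5-diene] (3.3 mol %), KOH (0.3 equiv), 8 (1.5 equiv), dioxane/H2O 10:1, 30 °C
Reagents that add atoms: none
Why: Transmetallation from boron to a hydroxo-rhodium complex (monovalent rhodium, chiral diene ligand) gives an aryl–rhodium species that inserts the enal C=C bond with the aryl group going to the β-carbon, and hydrolysis of the resulting oxa-π-allyl rhodium species releases aldehyde 13 and regenerates Rh–OH. The closest known reaction is the Hayashi–Miyaura 1,4-addition of arylboronic acids to β-aryl enals under rhodium/chiral-diene catalysis, the free ortho-hydroxyl being the only extension. Ring C(u) then closes by 6-exo-trig hemiacetalisation of the C8a(u) hydroxyl onto the aldehyde carbon C2(u), which also masks the aldehyde against aldol reaction or a second addition. C4(u) is set by the diene ligand through enantioface selection of the E-enal at the insertion step (aryl to the Si face of the β-carbon), whereas C2(u) is left as an anomeric mixture because it is ionised in steps 9 and 10. Site selectivity on ring A(u) is secured by boron, which marks the hindered C4a(u) position next to oxygen, and 1,4- over 1,2-addition by the diene ligand; excess boronic acid and the low temperature should offset protodeboronation.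

Step 9
Reactants: 14 (4S)-7,8-bis(benzyloxy)-4-[2,3-bis(benzyloxy)-4-(methoxymethoxy)phenyl]chroman-2-ol
Product: 15 (4S)-7,8-bis(benzyloxy)-4-[2,3-bis(benzyloxy)-4-(methoxymethoxy)phenyl]-2-(phenylsulfonyl)chroman (both C2 epimers)
Conditions: PhSO2H, CaCl2, CH2Cl2, rt
Reagents that add atoms: benzenesulfinic acid O=S(O)c1ccccc1
Why: Acid-promoted exchange at the hemiacetal carbon (2-sulfonyl cyclic ether formation), in which the lactol ionises to the chromanyl oxocarbenium ion that is captured at sulfur by sulfinate while CaCl2 takes up the water.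

Step 10
Reactants: 15 (4S)-7,8-bis(benzyloxy)-4-[2,3-bis(benzyloxy)-4-(methoxymethoxy)phenyl]-2-(phenylsulfonyl)chroman; 16 1-(benzyloxy)-4-bromobenzene
Product: 19 (2S,4S)-7,8-bis(benzyloxy)-2-[4-(benzyloxy)phenyl]-4-[2,3-bis(benzyloxy)-4-(methoxymethoxy)phenyl]chroman, via [4-(benzyloxy)phenyl]magnesium bromide 17 (not isolated), via [4-(benzyloxy)phenyl]zinc bromide 18 (not isolated)
Conditions: 16, Mg, THF; ZnBr2, THF, rt; then 15, rt
Reagents that add atoms: none
Why: Substitution of a 2-sulfonyl cyclic ether by an arylzinc reagent, in which zinc-assisted loss of sulfinate regenerates the oxocarbenium ion and the aryl group is transferred to C2(u) on the face opposite the C4(u) aryl group (axial attack on the half-chair with that group pseudo-equatorial), setting C2(u) as S in a 2,4-trans flavan.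

Step 11
Reactants: 19 (2S,4S)-7,8-bis(benzyloxy)-2-[4-(benzyloxy)phenyl]-4-[2,3-bis(benzyloxy)-4-(methoxymethoxy)phenyl]chroman
Product: 20 2,3-bis(benzyloxy)-4-{(2S,4S)-7,8-bis(benzyloxy)-2-[4-(benzyloxy)phenyl]chroman-4-yl}phenol
Conditions: HCl (cat.), MeOH/THF, 40 °C
Reagents that add atoms: none
Why: Acid-catalysed acetal cleavage (transacetalisation to methanol) removes the MOM group, while benzyl ethers and the flavan ether should be stable to dilute HCl at 40 °C.

Step 12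
Reactants: 20 2,3-bis(benzyloxy)-4-{(2S,4S)-7,8-bis(benzyloxy)-2-[4-(benzyloxy)phenyl]chroman-4-yl}phenol
Product: 22 3,4-bis(benzyloxy)-5-Fl-2-hydroxybenzaldehyde, via 2,3-bis(benzyloxy)-4-Fl-6-(hydroxymethyl)phenol magnesium salt 21 (not isolated)
Conditions: MgCl2, Et3N, (CH2O)n, THF, reflux; aq. HCl
Reagents that add atoms: formaldehyde (as paraformaldehyde) C=O
Why: Magnesium-mediated ortho-formylation (Casnati–Skattebøl reaction), in which the magnesium phenoxide reacts with formaldehyde only at the free ortho carbon C4a(l) and the benzylic alkoxide 21 is oxidised by a second formaldehyde through hydride transfer.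

Step 13
Reactants: 22 3,4-bis(benzyloxy)-5-Fl-2-hydroxybenzaldehyde
Product: 23 3,4-bis(benzyloxy)-5-Fl-2-[(tert-butyldimethylsilyl)oxy]benzaldehyde
Conditions: TBSOTf, 2,6-lutidine, CH2Cl2, 0 °C
Reagents that add atoms: tert-butyldimethylsilyl trifluoromethanesulfonate CC(C)(C)[Si](C)(C)OS(=O)(=O)C(F)(F)F
Why: Silylation of the hindered, hydrogen-bonded phenol with the reactive silyl triflate removes the acidic proton that would interfere with the zinc reagent of step 14.

Step 14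
Reactants: 23 3,4-bis(benzyloxy)-5-Fl-2-[(tert-butyldimethylsilyl)oxy]benzaldehyde; 24 1-(benzyloxy)-4-ethynylbenzene
Product: 26 (1S)-1-[3,4-bis(benzyloxy)-5-Fl-2-(TBSO)phenyl]-3-[4-(benzyloxy)phenyl]prop-2-yn-1-ol, via ethyl{[4-(benzyloxy)phenyl]ethynyl}zinc 25 (not isolated)
Conditions: 24, Et2Zn, toluene, reflux; then (S)-BINOL (20 mol %), Ti(OiPr)4 (50 mol %), CH2Cl2, 23, rt
Reagents that add atoms: none
Why: Catalytic asymmetric alkynylzinc addition to an aryl aldehyde under BINOL–Ti(OiPr)4 control, the ligand directing the alkynyl group to the Si face of the formyl group and so setting C4(l) (S here, R in the target after the neighbours change) without influence from the remote upper unit.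

Step 15
Reactants: 26 (1S)-1-[3,4-bis(benzyloxy)-5-Fl-2-(TBSO)phenyl]-3-[4-(benzyloxy)phenyl]prop-2-yn-1-ol
Product: 27 (1S)-1-[3,4-bis(benzyloxy)-5-Fl-2-(TBSO)phenyl]-3-[4-(benzyloxy)phenyl]-1-(TBSO)prop-2-yne
Conditions: TBSOTf, 2,6-lutidine, CH2Cl2, 0 °C
Reagents that add atoms: tert-butyldimethylsilyl trifluoromethanesulfonate CC(C)(C)[Si](C)(C)OS(=O)(=O)C(F)(F)F
Why: Silyl ether formation at the secondary propargylic alcohol keeps C4(l)–O from being activated or forming an ortho-quinone methide in the Mitsunobu step.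

Step 16
Reactants: 27 (1S)-1-[3,4-bis(benzyloxy)-5-Fl-2-(TBSO)phenyl]-3-[4-(benzyloxy)phenyl]-1-(TBSO)prop-2-yne
Product: 28 (1S,2Z)-1-[3,4-bis(benzyloxy)-5-Fl-2-(TBSO)phenyl]-3-[4-(benzyloxy)phenyl]-1-(TBSO)prop-2-ene
Conditions: H2 (1 atm), Pd/CaCO3 poisoned with Pb(OAc)2, quinoline, EtOAc, rt
Reagents that add atoms: none
Why: Lindlar semi-hydrogenation adds one equivalent of H2 syn on the poisoned palladium surface to give the Z-alkene and should leave the benzyl ethers untouched.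

Step 17
Reactants: 28 (1S,2Z)-1-[3,4-bis(benzyloxy)-5-Fl-2-(TBSO)phenyl]-3-[4-(benzyloxy)phenyl]-1-(TBSO)prop-2-ene
Product: 29 (1S,2S,3R)-1-[4-(benzyloxy)phenyl]-3-[3,4-bis(benzyloxy)-5-Fl-2-(TBSO)phenyl]-3-(TBSO)propane-1,2-diol
Conditions: OsO4 (5 mol %), NMO, acetone/H2O, rt
Reagents that add atoms: osmium tetroxide (catalytic oxygen carrier) O=[Os](=O)(=O)=O; N-methylmorpholine N-oxide C[N+]1([O-])CCOCC1; water O
Why: Upjohn dihydroxylation adds syn to the Z-alkene in the A(1,3)-controlled conformer (H on C4(l) in the alkene plane) with OsO4 approaching anti to the allylic silyloxy group, as in the empirical rule for allylic ethers, which should give the all-erythro arrangement and so set C3(l) and C2(l) relative to C4(l).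

Step 18
Reactants: 29 (1S,2S,3R)-1-[4-(benzyloxy)phenyl]-3-[3,4-bis(benzyloxy)-5-Fl-2-(TBSO)phenyl]-3-(TBSO)propane-1,2-diol
Product: 30 (1S,2S,3R)-1-[4-(benzyloxy)phenyl]-3-[3,4-bis(benzyloxy)-5-Fl-2-hydroxyphenyl]-3-(TBSO)propane-1,2-diol
Conditions: KHF2, MeOH/THF, rt
Reagents that add atoms: none
Why: Fluoride cleavage that is selective for the aryl silyl ether (phenoxide being the better leaving group), KHF2 in methanol leaving the secondary alkyl TBS ether in place.

Step 19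
Reactants: 30 (1S,2S,3R)-1-[4-(benzyloxy)phenyl]-3-[3,4-bis(benzyloxy)-5-Fl-2-hydroxyphenyl]-3-(TBSO)propane-1,2-diol
Product: 31 (2R,3S,4R)-7,8-bis(benzyloxy)-2-[4-(benzyloxy)phenyl]-6-Fl-4-(TBSO)chroman-3-ol
Conditions: PPh3, DIAD, THF, 0 °C to rt
Reagents that add atoms: none
Why: Intramolecular Mitsunobu etherification, in which the phenol displaces the activated benzylic C2(l)–OH with inversion (6-exo-tet), closing ring C(l) and turning the erythro diol into the 2,3-cis chroman, while the hindered non-benzylic C3(l)–OH is not activated.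

Step 20
Reactants: 31 (2R,3S,4R)-7,8-bis(benzyloxy)-2-[4-(benzyloxy)phenyl]-6-Fl-4-(TBSO)chroman-3-ol
Product: 32 (2R,3R,4R)-7,8-bis(benzyloxy)-2-[4-(benzyloxy)phenyl]-6-Fl-chroman-3,4-diol
Conditions: TBAF, THF, 0 °C to rt
Reagents that add atoms: none
Why: Fluoride-induced desilylation of the benzylic silyl ether under non-acidic conditions spares the ionisable C4(l)–O bond.

Step 21
Reactants: 32 (2R,3R,4R)-7,8-bis(benzyloxy)-2-[4-(benzyloxy)phenyl]-6-Fl-chroman-3,4-diol
Product: 33 (2R,3R,4R)-6-[(2S,4S)-7,8-dihydroxy-2-(4-hydroxyphenyl)chroman-4-yl]-2-(4-hydroxyphenyl)chroman-3,4,7,8-tetrol (CNP0209379.1)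
Conditions: H2 (1 atm), Pd(OH)2/C, degassed EtOAc/MeOH, rt
Reagents that add atoms: none
Why: Catalytic hydrogenolysis of the six benzyl ethers under neutral conditions at 1 atm, stopped at complete debenzylation so that the benzylic C4(l)–OH and the two benzylic C2–O1 bonds should not be reduced.

**Compound list**

1 | 2,3-dihydroxybenzaldehyde | O=Cc1cccc(O)c1O | starting material
2 | 2,3-bis(benzyloxy)benzaldehyde | O=Cc1cccc(OCc2ccccc2)c1OCc1ccccc1 | intermediate
3 | 2,3-bis(benzyloxy)phenyl formate | O=COc1cccc(OCc2ccccc2)c1OCc1ccccc1 | intermediate (not isolated)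
4 | 2,3-bis(benzyloxy)phenol | Oc1cccc(OCc2ccccc2)c1OCc1ccccc1 | intermediate
5 | 2,3-bis(benzyloxy)-6-bromophenol | Oc1c(Br)ccc(OCc2ccccc2)c1OCc1ccccc1 | intermediate
6 | lithium 2,3-bis(benzyloxy)-6-lithiophenolate | [Li]Oc1c([Li])ccc(OCc2ccccc2)c1OCc1ccccc1 | intermediate (not isolated)
7 | dilithium [3,4-bis(benzyloxy)-2-oxidophenyl]tri(propan-2-yloxy)borate | CC(C)O[B-](OC(C)C)(OC(C)C)c1ccc(OCc2ccccc2)c(OCc2ccccc2)c1[O-].[Li+].[Li+] | intermediate (not isolated)
8 | [3,4-bis(benzyloxy)-2-hydroxyphenyl]boronic acid | OB(O)c1ccc(OCc2ccccc2)c(OCc2ccccc2)c1O | intermediate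
9 | 2,3,4-trihydroxybenzaldehyde | O=Cc1ccc(O)c(O)c1O | starting material
10 | 2,3-dihydroxy-4-(methoxymethoxy)benzaldehyde | O=Cc1ccc(OCOC)c(O)c1O | intermediate
11 | 2,3-bis(benzyloxy)-4-(methoxymethoxy)benzaldehyde | O=Cc1ccc(OCOC)c(OCc2ccccc2)c1OCc1ccccc1 | intermediate
12 | (E)-3-[2,3-bis(benzyloxy)-4-(methoxymethoxy)phenyl]prop-2-enal | O=C/C=C/c1ccc(OCOC)c(OCc2ccccc2)c1OCc1ccccc1 | intermediate
13 | (3R)-3-[3,4-bis(benzyloxy)-2-hydroxyphenyl]-3-[2,3-bis(benzyloxy)-4-(methoxymethoxy)phenyl]propanal | O=CC[C@@H](c1ccc(OCOC)c(OCc2ccccc2)c1OCc1ccccc1)c1ccc(OCc2ccccc2)c(OCc2ccccc2)c1O | intermediate (not isolated)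
14 | (4S)-7,8-bis(benzyloxy)-4-[2,3-bis(benzyloxy)-4-(methoxymethoxy)phenyl]chroman-2-ol (both C2 epimers) | OC1C[C@@H](c2ccc(OCOC)c(OCc3ccccc3)c2OCc2ccccc2)c2ccc(OCc3ccccc3)c(OCc3ccccc3)c2O1 | intermediate
15 | (4S)-7,8-bis(benzyloxy)-4-[2,3-bis(benzyloxy)-4-(methoxymethoxy)phenyl]-2-(phenylsulfonyl)chroman (both C2 epimers) | O=S(=O)(c1ccccc1)C1C[C@@H](c2ccc(OCOC)c(OCc3ccccc3)c2OCc2ccccc2)c2ccc(OCc3ccccc3)c(OCc3ccccc3)c2O1 | intermediate
16 | 1-(benzyloxy)-4-bromobenzene | Brc1ccc(OCc2ccccc2)cc1 | starting material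
17 | [4-(benzyloxy)phenyl]magnesium bromide | Br[Mg]c1ccc(OCc2ccccc2)cc1 | intermediate (not isolated)
18 | [4-(benzyloxy)phenyl]zinc bromide | Br[Zn]c1ccc(OCc2ccccc2)cc1 | intermediate (not isolated)
19 | (2S,4S)-7,8-bis(benzyloxy)-2-[4-(benzyloxy)phenyl]-4-[2,3-bis(benzyloxy)-4-(methoxymethoxy)phenyl]chroman (2,4-trans) | c1ccccc1COc1ccc([C@@H]2C[C@@H](c3ccc(OCOC)c(OCc4ccccc4)c3OCc3ccccc3)c3ccc(OCc4ccccc4)c(OCc4ccccc4)c3O2)cc1 | intermediate
20 | 2,3-bis(benzyloxy)-4-{(2S,4S)-7,8-bis(benzyloxy)-2-[4-(benzyloxy)phenyl]chroman-4-yl}phenol | c1ccccc1COc1ccc([C@@H]2C[C@@H](c3ccc(O)c(OCc4ccccc4)c3OCc3ccccc3)c3ccc(OCc4ccccc4)c(OCc4ccccc4)c3O2)cc1 | intermediate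
21 | 2,3-bis(benzyloxy)-4-Fl-6-(hydroxymethyl)phenol (formed as its magnesium salt; drawn neutral) | c1ccccc1COc1ccc([C@@H]2C[C@@H](c3cc(CO)c(O)c(OCc4ccccc4)c3OCc3ccccc3)c3ccc(OCc4ccccc4)c(OCc4ccccc4)c3O2)cc1 | intermediate (not isolated)
22 | 3,4-bis(benzyloxy)-5-Fl-2-hydroxybenzaldehyde | c1ccccc1COc1ccc([C@@H]2C[C@@H](c3cc(C=O)c(O)c(OCc4ccccc4)c3OCc3ccccc3)c3ccc(OCc4ccccc4)c(OCc4ccccc4)c3O2)cc1 | intermediate
23 | 3,4-bis(benzyloxy)-5-Fl-2-[(tert-butyldimethylsilyl)oxy]benzaldehyde | c1ccccc1COc1ccc([C@@H]2C[C@@H](c3cc(C=O)c(O[Si](C)(C)C(C)(C)C)c(OCc4ccccc4)c3OCc3ccccc3)c3ccc(OCc4ccccc4)c(OCc4ccccc4)c3O2)cc1 | intermediate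
24 | 1-(benzyloxy)-4-ethynylbenzene | C#Cc1ccc(OCc2ccccc2)cc1 | starting material
25 | ethyl{[4-(benzyloxy)phenyl]ethynyl}zinc | CC[Zn]C#Cc1ccc(OCc2ccccc2)cc1 | intermediate (not isolated)
26 | (1S)-1-[3,4-bis(benzyloxy)-5-Fl-2-(TBSO)phenyl]-3-[4-(benzyloxy)phenyl]prop-2-yn-1-ol | c1ccccc1COc1ccc([C@@H]2C[C@@H](c3cc([C@@H](O)C#Cc4ccc(OCc5ccccc5)cc4)c(O[Si](C)(C)C(C)(C)C)c(OCc4ccccc4)c3OCc3ccccc3)c3ccc(OCc4ccccc4)c(OCc4ccccc4)c3O2)cc1 | intermediate
27 | (1S)-1-[3,4-bis(benzyloxy)-5-Fl-2-(TBSO)phenyl]-3-[4-(benzyloxy)phenyl]-1-(TBSO)prop-2-yne | c1ccccc1COc1ccc([C@@H]2C[C@@H](c3cc([C@@H](O[Si](C)(C)C(C)(C)C)C#Cc4ccc(OCc5ccccc5)cc4)c(O[Si](C)(C)C(C)(C)C)c(OCc4ccccc4)c3OCc3ccccc3)c3ccc(OCc4ccccc4)c(OCc4ccccc4)c3O2)cc1 | intermediate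
28 | (1S,2Z)-1-[3,4-bis(benzyloxy)-5-Fl-2-(TBSO)phenyl]-3-[4-(benzyloxy)phenyl]-1-(TBSO)prop-2-ene | c1ccccc1COc1ccc([C@@H]2C[C@@H](c3cc([C@@H](O[Si](C)(C)C(C)(C)C)/C=C\c4ccc(OCc5ccccc5)cc4)c(O[Si](C)(C)C(C)(C)C)c(OCc4ccccc4)c3OCc3ccccc3)c3ccc(OCc4ccccc4)c(OCc4ccccc4)c3O2)cc1 | intermediate
29 | (1S,2S,3R)-1-[4-(benzyloxy)phenyl]-3-[3,4-bis(benzyloxy)-5-Fl-2-(TBSO)phenyl]-3-(TBSO)propane-1,2-diol | c1ccccc1COc1ccc([C@@H]2C[C@@H](c3cc([C@@H](O[Si](C)(C)C(C)(C)C)[C@@H](O)[C@@H](O)c4ccc(OCc5ccccc5)cc4)c(O[Si](C)(C)C(C)(C)C)c(OCc4ccccc4)c3OCc3ccccc3)c3ccc(OCc4ccccc4)c(OCc4ccccc4)c3O2)cc1 | intermediate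
30 | (1S,2S,3R)-1-[4-(benzyloxy)phenyl]-3-[3,4-bis(benzyloxy)-5-Fl-2-hydroxyphenyl]-3-(TBSO)propane-1,2-diol | c1ccccc1COc1ccc([C@@H]2C[C@@H](c3cc([C@@H](O[Si](C)(C)C(C)(C)C)[C@@H](O)[C@@H](O)c4ccc(OCc5ccccc5)cc4)c(O)c(OCc4ccccc4)c3OCc3ccccc3)c3ccc(OCc4ccccc4)c(OCc4ccccc4)c3O2)cc1 | intermediate
31 | (2R,3S,4R)-7,8-bis(benzyloxy)-2-[4-(benzyloxy)phenyl]-6-Fl-4-(TBSO)chroman-3-ol | c1ccccc1COc1ccc([C@@H]2C[C@@H](c3cc4c(c(OCc5ccccc5)c3OCc3ccccc3)O[C@H](c3ccc(OCc5ccccc5)cc3)[C@H](O)[C@@H]4O[Si](C)(C)C(C)(C)C)c3ccc(OCc4ccccc4)c(OCc4ccccc4)c3O2)cc1 | intermediate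
32 | (2R,3R,4R)-7,8-bis(benzyloxy)-2-[4-(benzyloxy)phenyl]-6-Fl-chroman-3,4-diol | c1ccccc1COc1ccc([C@@H]2C[C@@H](c3cc4c(c(OCc5ccccc5)c3OCc3ccccc3)O[C@H](c3ccc(OCc5ccccc5)cc3)[C@H](O)[C@@H]4O)c3ccc(OCc4ccccc4)c(OCc4ccccc4)c3O2)cc1 | intermediate
33 | (2R,3R,4R)-6-[(2S,4S)-7,8-dihydroxy-2-(4-hydroxyphenyl)chroman-4-yl]-2-(4-hydroxyphenyl)chroman-3,4,7,8-tetrol | Oc1ccc([C@@H]2C[C@@H](c3cc4c(c(O)c3O)O[C@H](c3ccc(O)cc3)[C@H](O)[C@@H]4O)c3ccc(O)c(O)c3O2)cc1 | target

**Step count**

Total steps: 21. Longest linear sequence: 18 steps (steps 1–4, then 8–21).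

**Steps most likely to fail**

Step 8. The electron-rich ortho-hydroxy boronic acid may protodeboronate faster than the aryl–rhodium species inserts the ortho-substituted β-aryl enal; 1,2-addition or weak enantioface discrimination are the other failure modes. The fallback sets out from 11 and returns at 14. Horner–Wadsworth–Emmons olefination of 11 (trimethyl phosphonoacetate, NaH, THF) gives methyl (E)-3-[2,3-bis(benzyloxy)-4-(methoxymethoxy)phenyl]prop-2-enoate F1. Rhodium/chiral-diene 1,4-addition of 8 to this ester, which has no 1,2-pathway and tolerates a higher temperature, is followed by lactonisation of the phenol onto the ester and gives (4S)-7,8-bis(benzyloxy)-4-[2,3-bis(benzyloxy)-4-(methoxymethoxy)phenyl]chroman-2-one F2. Partial reduction with i-Bu2AlH (CH2Cl2, −78 °C) returns lactol 14.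

Step 10. The 2-sulfonylchroman may ionise reluctantly, because an oxocarbenium ion on an aryl oxygen is less stabilised than in the alkyl cases; elimination to the 4H-chromene or incomplete trans selectivity in the aryl transfer may also occur. The fallback sets out from 14 and returns at 19. Excess Grignard reagent 17 adds to the open form of 14 and gives (3R)-1-[4-(benzyloxy)phenyl]-3-[3,4-bis(benzyloxy)-2-hydroxyphenyl]-3-[2,3-bis(benzyloxy)-4-(methoxymethoxy)phenyl]propan-1-ol F3 as a mixture of carbinol epimers. MnO2 in CH2Cl2 oxidises the benzylic alcohol to the corresponding propan-1-one F4. Corey–Bakshi–Shibata reduction with (S)-2-methyl-CBS-oxazaborolidine and BH3·SMe2 gives the (1R,3R)-propan-1-ol F5. Mitsunobu ring closure (PPh3, DIAD) with inversion then returns 19, with C2(u) under reagent control.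

Step 17. Facial selectivity of the osmylation may be poor, because the bulky ring A(l) aryl group sits on the face that the allylic-oxygen rule prefers, and the threo isomer would then form. The fallback sets out from 28 and returns at 31. Reagent-controlled Jacobsen epoxidation of the Z-alkene uses the matching enantiomer of N,N'-bis(3,5-di-tert-butylsalicylidene)-1,2-cyclohexanediaminomanganese chloride (a (salen)MnCl complex of trivalent manganese) with NaOCl and 4-phenylpyridine N-oxide in CH2Cl2 at 0 °C. It gives the cis-epoxide (2S,3S)-2-[4-(benzyloxy)phenyl]-3-{(R)-[3,4-bis(benzyloxy)-5-Fl-2-(TBSO)phenyl](TBSO)methyl}oxirane F6. KHF2 in methanol then frees the phenol, which opens the epoxide at the benzylic carbon C2(l) with inversion (6-endo, with a trace of camphorsulfonic acid if needed) and gives 31 directly.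

**Further compounds**

F1 | step 8 | methyl (E)-3-[2,3-bis(benzyloxy)-4-(methoxymethoxy)phenyl]prop-2-enoate | COC(=O)/C=C/c1ccc(OCOC)c(OCc2ccccc2)c1OCc1ccccc1
F2 | step 8 | (4S)-7,8-bis(benzyloxy)-4-[2,3-bis(benzyloxy)-4-(methoxymethoxy)phenyl]chroman-2-one | O=C1C[C@@H](c2ccc(OCOC)c(OCc3ccccc3)c2OCc2ccccc2)c2ccc(OCc3ccccc3)c(OCc3ccccc3)c2O1
F3 | step 10 | (3R)-1-[4-(benzyloxy)phenyl]-3-[3,4-bis(benzyloxy)-2-hydroxyphenyl]-3-[2,3-bis(benzyloxy)-4-(methoxymethoxy)phenyl]propan-1-ol (both C1 epimers) | OC(C[C@@H](c1ccc(OCOC)c(OCc2ccccc2)c1OCc1ccccc1)c1ccc(OCc2ccccc2)c(OCc2ccccc2)c1O)c1ccc(OCc2ccccc2)cc1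
F4 | step 10 | (3R)-1-[4-(benzyloxy)phenyl]-3-[3,4-bis(benzyloxy)-2-hydroxyphenyl]-3-[2,3-bis(benzyloxy)-4-(methoxymethoxy)phenyl]propan-1-one | O=C(C[C@@H](c1ccc(OCOC)c(OCc2ccccc2)c1OCc1ccccc1)c1ccc(OCc2ccccc2)c(OCc2ccccc2)c1O)c1ccc(OCc2ccccc2)cc1
F5 | step 10 | (1R,3R)-1-[4-(benzyloxy)phenyl]-3-[3,4-bis(benzyloxy)-2-hydroxyphenyl]-3-[2,3-bis(benzyloxy)-4-(methoxymethoxy)phenyl]propan-1-ol | O[C@H](C[C@@H](c1ccc(OCOC)c(OCc2ccccc2)c1OCc1ccccc1)c1ccc(OCc2ccccc2)c(OCc2ccccc2)c1O)c1ccc(OCc2ccccc2)cc1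
F6 | step 17 | (2S,3S)-2-[4-(benzyloxy)phenyl]-3-{(R)-[3,4-bis(benzyloxy)-5-Fl-2-(TBSO)phenyl](TBSO)methyl}oxirane (cis-epoxide) | c1ccccc1COc1ccc([C@@H]2C[C@@H](c3cc([C@@H](O[Si](C)(C)C(C)(C)C)[C@H]6O[C@H]6c4ccc(OCc5ccccc5)cc4)c(O[Si](C)(C)C(C)(C)C)c(OCc4ccccc4)c3OCc3ccccc3)c3ccc(OCc4ccccc4)c(OCc4ccccc4)c3O2)cc1
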